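## Retrosynthetic overview

1. Iridoid numbering is used: C1 acyloxy acetal, O2, C3=C4, ring-fusion C5 and C9, C6, C7, C8, C10 on C8, C11 on C4; β is the face of H5 and H9. The plan rests on the cis-fused cyclopenta[c]pyran core, in which dihydropyran ring A (C1, O2, C3, C4, C5, C9) and cyclopentane ring B (C5 to C9) share the C5–C9 bond and ring B lies on the face of ring A opposite to the C1 oxygen.
2. Last bonds made: O–C7 (a protected Z-coumaric acid opens a 7,8-α-epoxide with inversion), O1–acyl (esterification of the C1 lactol) and C4–C11 (methoxycarbonylation of a C4 enol triflate).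
3. Key disconnection: C8–C9 and C5–C6, a phosphine-catalysed allenoate (3+2) annulation across the C5=C9 enone of a 6-acyloxypyranone whose acetal carbon steers the attack.
4. Ring order: ring A first (oxidative ring expansion of a furan, C1 fixed by acylative dynamic kinetic resolution), ring B second ((3+2) annulation).
5. Sequence rules: the C4 ketone is masked as the triflate before the C10 ester meets hydride. The 7,8-alkene is oxidised while C3=C4 is a deactivated β-alkoxyacrylate. The pivalate leaves in the same hydride step that reduces C11, before any other ester is present.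

Key step: step 3

Assumption: the (S)-antipode of benzotetramisole is taken to favour the (R)-lactol, which gives the (S)-pivalate, by analogy with its preference among related lactols; both antipodes are commercial, so the other one is used if the sense is reversed.

## Route

Step 1
Reactants: 1 furfuryl alcohol
Product: 2 6-hydroxy-2H-pyran-3(6H)-one (racemic lactol)
Conditions: mCPBA, CH2Cl2, 0 °C to rt
Reagents that add atoms: mCPBA (3-chloroperoxybenzoic acid), O=C(OO)c1cccc(Cl)c1
Why: Achmatowicz rearrangement: peracid oxidation of the electron-rich furan and recyclisation through the side-chain hydroxyl should expand the five-membered ring to the pyranone lactol, which already holds C1, O2, C3, C4, C5 and C9 of ring A; the lactol carbon is not yet configurationally fixed.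

Step 2
Reactants: 2 6-hydroxy-2H-pyran-3(6H)-one
Product: 3 (S)-6-pivaloyloxy-2H-pyran-3(6H)-one
Conditions: pivalic anhydride, (S)-benzotetramisole (10 mol %), iPr2NEt, toluene, 0 °C to rt
Reagents that add atoms: pivalic anhydride, CC(C)(C)C(=O)OC(=O)C(C)(C)C
Why: Acylative dynamic kinetic resolution with a chiral isothiourea acyl-transfer catalyst, a reaction type known for Achmatowicz lactols: the lactol enantiomers interconvert by base-promoted ring–chain tautomerism while the chiral N-acyl isothiouronium ion should acylate one of them faster, which fixes C1 as S.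

Step 3
Reactants: 3 (S)-6-pivaloyloxy-2H-pyran-3(6H)-one; 4 ethyl buta-2,3-dienoate
Product: 6 ethyl (1S,4aS,7aS)-4-oxo-1-pivaloyloxy-1,3,4,4a,5,7a-hexahydrocyclopenta[c]pyran-7-carboxylate, via phosphonium dienolate zwitterion 5 (not isolated)
Conditions: PPh3 (20 mol %), toluene, 110 °C, slow addition of 4
Reagents that add atoms: none
Why: PPh3 adds to the central carbon of 4 to give zwitterion 5, whose ester-bearing α-carbon (future C8) adds to the enone β-carbon C9; the resulting C5 enolate then attacks the CH2 terminus of the vinylphosphonium unit (future C6), and a proton shift followed by loss of PPh3 leaves the C7=C8 enoate. The closest known reaction type is the Lu phosphine-catalysed allenoate–enone (3+2) annulation, which is established for electron-poor cyclic enones. Ring B closes in the second C–C bond formation, a formally 5-endo-trig conjugate addition of the enolate to the vinylphosphonium ion within a stepwise (3+2) process. C9 is controlled by the C1 stereocentre: the pivalate is held pseudo-axial by the anomeric effect and screens the β face, so the dipole should arrive from the α face, anti to O1. C5 is controlled by C9, because the three-carbon bridge can reach C5 only from the face on which it is already bound, which enforces the cis ring fusion with H5 and H9 β. The step needs α- rather than γ-regiochemistry and needs the acyloxy enone to survive: the higher charge density at the α-carbon of the unsubstituted dipole and the strongly polarised, cis-locked enone should secure the first, and the neutral phosphine together with the poor, hindered pivalate leaving group should hold back elimination towards an oxidopyrylium species.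

Step 4
Reactants: 6 cycloadduct ketone
Product: 8 ethyl (1S,4aS,7aS)-1-pivaloyloxy-4-(trifluoromethylsulfonyloxy)-1,4a,5,7a-tetrahydrocyclopenta[c]pyran-7-carboxylate (C3=C4 enol triflate), via potassium enolate 7 (not isolated)
Conditions: KN(SiMe3)2, THF, −78 °C; then N-(5-chloro-2-pyridyl)bis(trifluoromethanesulfonimide), −78 °C
Reagents that add atoms: N-(5-chloro-2-pyridyl)bis(trifluoromethanesulfonimide), O=S(=O)(N(c1ccc(Cl)cn1)S(=O)(=O)C(F)(F)F)C(F)(F)F
Why: Kinetic enolisation and O-sulfonylation: the bulky amide should remove one of the unhindered C3 protons, acidified by O2, rather than the ring-fusion C5–H, and trapping at −78 °C precedes enolate equilibration, so the C3=C4 bond is placed and the ketone is masked before any hydride is used.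

Step 5
Reactants: 8 enol triflate
Product: 9 C10 allylic alcohol (1β-pivaloyloxy; 4-triflyloxy; C3=C4 and C7=C8; 8-CH2OH; H5 and H9 β)
Conditions: iBu2AlH (2.2 equiv), CH2Cl2, −78 °C; aq. potassium sodium tartrate
Reagents that add atoms: none
Why: Chemoselective iBu2AlH reduction of an ester to the primary alcohol: the unhindered ethyl enoate should react well before the tert-alkyl carboxylate at C1, the vinyl triflate is inert to hydride at −78 °C, and no ketone is left to compete.

Step 6
Reactants: 9 C10 allylic alcohol
Product: 10 C10 tert-butyldimethylsilyl ether of 9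
Conditions: TBSCl, imidazole, CH2Cl2, 0 °C to rt
Reagents that add atoms: tert-butyldimethylsilyl chloride, CC(C)(C)[Si](C)(C)Cl
Why: Imidazole-promoted silylation of a primary alcohol, which keeps O10 out of the later hydride and acylation steps.

Step 7
Reactants: 10 silyl ether triflate
Product: 11 methyl (1S,4aS,7aS)-7-[(tert-butyldimethylsilyloxy)methyl]-1-pivaloyloxy-1,4a,5,7a-tetrahydrocyclopenta[c]pyran-4-carboxylate
Conditions: Pd(OAc)2 (5 mol %), PPh3, CO (1 atm), Et3N, MeOH/DMF, 40 °C
Reagents that add atoms: carbon monoxide, [C-]#[O+]; methanol, CO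
Why: Palladium-catalysed methoxycarbonylation of an enol triflate (oxidative addition to zerovalent palladium, CO insertion, methanolysis) should add C11 without touching the acetal ester, and it turns C3=C4 into an electron-poor β-alkoxyacrylate.

Step 8
Reactants: 11 C11 methyl ester
Product: 12 7β-bromo-8α-hydroxy derivative of 11 (1S,4aS,6S,7R,7aS)
Conditions: NBS, THF/H2O (4:1), 0 °C, dark
Reagents that add atoms: N-bromosuccinimide, O=C1CCC(=O)N1Br; water, O
Why: Bromohydrin formation by anti addition: bromine should bridge the trisubstituted C7=C8 bond from the convex β face (the face of H5 and H9) and water should open the bridge from the α face at the tertiary C8, which sets 8α-OH with C10 β and 7β-Br, while the push–pull C3=C4 bond is too electron-poor to compete and the regioisomeric trans-bromohydrin would lead to the same epoxide.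

Step 9
Reactants: 12 bromohydrin
Product: 13 7,8-α-epoxide (1β-pivaloyloxy; 4-CO2Me; 10-OTBS)
Conditions: DBU, CH2Cl2, rt
Reagents that add atoms: none
Why: Base-induced 3-exo-tet closure of a trans-bromohydrin (intramolecular Williamson reaction): the 8α-oxygen displaces the 7β-bromide with inversion, which puts the epoxide on the concave α face, the face a peracid would not choose.

Step 10
Reactants: 13 α-epoxide
Product: 14 C1 lactol C11 allylic alcohol (7,8-α-epoxide; 10-OTBS; β-anomer drawn)
Conditions: iBu2AlH (5 equiv), CH2Cl2, −78 °C; aq. potassium sodium tartrate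
Reagents that add atoms: none
Why: Exhaustive iBu2AlH reduction of both esters: the C11 methyl ester goes to the allylic alcohol and the pivalate is cleaved to an aluminium lactolate that stays closed at −78 °C, the epoxide and silyl ether being inert at this temperature; the pivalate has to leave here because it could not be removed selectively once other esters are present.

Step 11
Reactants: 14 lactol diol
Product: 15 C11 tert-butyldimethylsilyl ether of 14 (free C1 lactol)
Conditions: TBSCl (1.05 equiv), imidazole, CH2Cl2, −20 to 0 °C
Reagents that add atoms: tert-butyldimethylsilyl chloride, CC(C)(C)[Si](C)(C)Cl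
Why: Rate-selective silylation: the unhindered primary allylic hydroxyl should react well before the secondary hemiacetal hydroxyl, a selectivity known for lactols of this ring system.

Step 12
Reactants: 15 lactol; 16 (R)-3-methylpentanoic acid
Product: 18 1β-[(R)-3-methylpentanoyloxy] 7,8-α-epoxide with 10- and 11-OTBS groups, via O-acylisourea 17 (not isolated)
Conditions: DCC, DMAP (10 mol %), CH2Cl2, 0 °C
Reagents that add atoms: none
Why: Steglich esterification of an equilibrating lactol: acylation should take place through the β-anomer, which is favoured by the anomeric effect and is trans to ring B, whereas the α face of C1 is crowded by C8 and the epoxide, so C1 is set again as S, and the β-stereocentre of the acid cannot epimerise.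

Step 13
Reactants: 18 bis-silyl ether
Product: 19 epoxy diol (1β-acyloxy; 7,8-α-epoxide; free 10-OH and 11-OH)
Conditions: Bu4NF/AcOH (1:1), THF, 0 °C to rt
Reagents that add atoms: none
Why: Fluoride desilylation of two primary silyl ethers, buffered with acetic acid so that no alkoxide builds up to start Payne rearrangement or acyl migration, which frees O10 as the directing group for the epoxide opening.

Step 14
Reactants: 20 4-hydroxybenzaldehyde
Product: 21 4-(triisopropylsilyloxy)benzaldehyde
Conditions: TIPSCl, imidazole, DMF, rt
Reagents that add atoms: triisopropylsilyl chloride, CC(C)[Si](Cl)(C(C)C)C(C)C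
Why: Standard silylation of a phenol; the bulky silyl group is chosen to outlast the later saponification and removes the phenoxide that would ease Z to E isomerisation.

Step 15
Reactants: 21 4-(triisopropylsilyloxy)benzaldehyde
Product: 22 methyl (Z)-3-[4-(triisopropylsilyloxy)phenyl]prop-2-enoate
Conditions: (CF3CH2O)2P(O)CH2CO2Me, KN(SiMe3)2, 18-crown-6, THF, −78 °C
Reagents that add atoms: methyl bis(2,2,2-trifluoroethyl)phosphonoacetate, COC(=O)CP(=O)(OCC(F)(F)F)OCC(F)(F)F
Why: Still–Gennari olefination: the electron-poor phosphonate with a dissociated potassium counter-ion makes elimination faster than equilibration of the adducts, so the kinetic Z-enoate should result from an aromatic aldehyde.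

Step 16
Reactants: 22 methyl (Z)-ester
Product: 23 (Z)-3-[4-(triisopropylsilyloxy)phenyl]prop-2-enoic acid
Conditions: LiOH·H2O, THF/MeOH/H2O, 0 °C to rt, dark; then 1 M HCl to pH 4
Reagents that add atoms: lithium hydroxide, [Li+].[OH-]
Why: Saponification by acyl–oxygen cleavage, which does not touch the alkene geometry, while the hindered aryl silyl ether should survive the short exposure to hydroxide.

Step 17
Reactants: 19 epoxy diol; 23 (Z)-acid
Product: 24 4'-O-triisopropylsilyl ether of the target
Conditions: Ti(OiPr)4 (2.5 equiv), CH2Cl2, rt, dark; aq. potassium sodium tartrate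
Reagents that add atoms: none
Why: Sharpless-type titanium-mediated opening of a 2,3-epoxy alcohol by a carboxylic acid: the C10 alkoxide and the epoxide oxygen chelate titanium and the carboxylate should attack the distal, secondary C7 from the open β face with inversion, which sets the 7β-ester (7S) and leaves the 8α-oxygen as the tertiary alcohol (8R), under mild non-basic conditions that keep the Z-alkene.

Step 18
Reactants: 24 silyl-protected target
Product: 25 CNP0217341.1 (target; 1S,4aS,6S,7R,7aS core; R side chain; Z-coumarate)
Conditions: Bu4NF/AcOH (1:1), THF, 0 °C, dark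
Reagents that add atoms: none
Why: Buffered fluoride cleavage of an aryl silyl ether, which is fast because phenoxide is a good leaving group from silicon and should leave the acetal ester, the enol ether and the Z-enoate untouched.

## Compound list

1 | furfuryl alcohol | OCc1ccco1 | starting material
2 | 6-hydroxy-2H-pyran-3(6H)-one (racemic, epimerising lactol) | OC1OCC(=O)C=C1 | intermediate
3 | (S)-6-pivaloyloxy-2H-pyran-3(6H)-one | CC(C)(C)C(=O)O[C@@H]1OCC(=O)C=C1 | intermediate
4 | ethyl buta-2,3-dienoate | C=C=CC(=O)OCC | starting material
5 | phosphonium dienolate zwitterion (PPh3 on the central carbon of 4) | CCOC(=O)[CH-]C(=C)[P+](c1ccccc1)(c1ccccc1)c1ccccc1 | intermediate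
6 | ethyl (1S,4aS,7aS)-4-oxo-1-pivaloyloxy-1,3,4,4a,5,7a-hexahydrocyclopenta[c]pyran-7-carboxylate | CC(C)(C)C(=O)O[C@@H]1OCC(=O)[C@H]2CC=C(C(=O)OCC)[C@@H]12 | intermediate
7 | potassium C3=C4 enolate of 6 | CC(C)(C)C(=O)O[C@@H]1OC=C([O-])[C@H]2CC=C(C(=O)OCC)[C@@H]12.[K+] | intermediate
8 | C3=C4 enol triflate of 6 | CC(C)(C)C(=O)O[C@@H]1OC=C(OS(=O)(=O)C(F)(F)F)[C@H]2CC=C(C(=O)OCC)[C@@H]12 | intermediate
9 | C10 allylic alcohol, 4-triflate, 1β-pivalate | CC(C)(C)C(=O)O[C@@H]1OC=C(OS(=O)(=O)C(F)(F)F)[C@H]2CC=C(CO)[C@@H]12 | intermediate
10 | C10 TBS ether of 9 | CC(C)(C)C(=O)O[C@@H]1OC=C(OS(=O)(=O)C(F)(F)F)[C@H]2CC=C(CO[Si](C)(C)C(C)(C)C)[C@@H]12 | intermediate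
11 | C11 methyl ester, 10-OTBS, 1β-pivalate, C7=C8 | CC(C)(C)C(=O)O[C@@H]1OC=C(C(=O)OC)[C@H]2CC=C(CO[Si](C)(C)C(C)(C)C)[C@@H]12 | intermediate
12 | 7β-bromo-8α-hydroxy bromohydrin | CC(C)(C)C(=O)O[C@@H]1OC=C(C(=O)OC)[C@H]2C[C@H](Br)[C@](O)(CO[Si](C)(C)C(C)(C)C)[C@@H]12 | intermediate
13 | 7,8-α-epoxide, 1β-pivalate, C11 methyl ester, 10-OTBS | CC(C)(C)C(=O)O[C@@H]1OC=C(C(=O)OC)[C@H]2C[C@H]3O[C@@]3(CO[Si](C)(C)C(C)(C)C)[C@@H]12 | intermediate
14 | C1 lactol (β-anomer drawn), 11-OH, 7,8-α-epoxide, 10-OTBS | O[C@@H]1OC=C(CO)[C@H]2C[C@H]3O[C@@]3(CO[Si](C)(C)C(C)(C)C)[C@@H]12 | intermediate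
15 | C1 lactol, 10,11-bis-OTBS, 7,8-α-epoxide | O[C@@H]1OC=C(CO[Si](C)(C)C(C)(C)C)[C@H]2C[C@H]3O[C@@]3(CO[Si](C)(C)C(C)(C)C)[C@@H]12 | intermediate
16 | (R)-3-methylpentanoic acid | CC[C@@H](C)CC(=O)O | starting material
17 | O-acylisourea from 16 and DCC | CC[C@@H](C)CC(=O)OC(=NC1CCCCC1)NC1CCCCC1 | intermediate
18 | 1β-[(R)-3-methylpentanoate], 10,11-bis-OTBS, 7,8-α-epoxide | CC[C@@H](C)CC(=O)O[C@@H]1OC=C(CO[Si](C)(C)C(C)(C)C)[C@H]2C[C@H]3O[C@@]3(CO[Si](C)(C)C(C)(C)C)[C@@H]12 | intermediate
19 | epoxy diol: 1β-[(R)-3-methylpentanoate], 10-OH, 11-OH, 7,8-α-epoxide | CC[C@@H](C)CC(=O)O[C@@H]1OC=C(CO)[C@H]2C[C@H]3O[C@@]3(CO)[C@@H]12 | intermediate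
20 | 4-hydroxybenzaldehyde | O=Cc1ccc(O)cc1 | starting material
21 | 4-(triisopropylsilyloxy)benzaldehyde | O=Cc1ccc(O[Si](C(C)C)(C(C)C)C(C)C)cc1 | intermediate
22 | methyl (Z)-3-[4-(triisopropylsilyloxy)phenyl]prop-2-enoate | COC(=O)/C=C\c1ccc(O[Si](C(C)C)(C(C)C)C(C)C)cc1 | intermediate
23 | (Z)-3-[4-(triisopropylsilyloxy)phenyl]prop-2-enoic acid | OC(=O)/C=C\c1ccc(O[Si](C(C)C)(C(C)C)C(C)C)cc1 | intermediate
24 | 4'-O-TIPS ether of the target | CC[C@@H](C)CC(=O)O[C@@H]1OC=C(CO)[C@H]2C[C@H](OC(=O)/C=C\c3ccc(O[Si](C(C)C)(C(C)C)C(C)C)cc3)[C@](O)(CO)[C@@H]12 | intermediate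
25 | CNP0217341.1 | CC[C@@H](C)CC(=O)O[C@@H]1OC=C(CO)[C@H]2C[C@H](OC(=O)/C=C\c3ccc(O)cc3)[C@](O)(CO)[C@@H]12 | target

## Step count and risks

Total step count: 18. Longest linear sequence: 15 (steps 1 to 13, then 17 and 18).

Steps most likely to fail:

1. **Step 17.** The titanium alkoxide at O10 may promote migration of the new ester from O7 to O10 or alcoholysis of the C1 ester, and the opening may be slow or stray to C8.
   - Fallback (sets out from 18, comes back at 25): the opening is moved ahead of the desilylation, and the nucleophile rather than the epoxide is activated.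
   - Bis-silyl ether 18 is heated in the dark with the caesium salt of 23 (23 in excess, Cs2CO3, DMF, 60 °C).
   - SN2 attack at the secondary C7 from the β face should give the fully silylated hydroxy ester F1, in which no free hydroxyl flanks an ester.
   - One buffered fluoride treatment (Bu4NF/AcOH, THF) then removes all three silyl groups to give 25.

2. **Step 8.** Facial selectivity of the bromine transfer may be poor, or NBS may attack the enol ether or an allylic position.
   - Fallback (sets out from 11, comes back at 13): substrate control is replaced by reagent control.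
   - Desilylation of 11 (Bu4NF/AcOH, THF) gives the C10 allylic alcohol F2.
   - Sharpless asymmetric epoxidation (Ti(OiPr)4, D-(−)-diethyl tartrate, tBuOOH, 4 Å molecular sieves, CH2Cl2, −20 °C) should deliver oxygen to the α face of C7=C8 against the convex-face bias and give the α-epoxy alcohol F3.
   - TBSCl/imidazole then returns 13.

3. **Step 2.** Transfer of the hindered pivaloyl group from the chiral catalyst may be slow, so that uncatalysed acylation and base-induced decay of the lactol erode the enantiomeric purity.
   - Fallback (sets out from 2, comes back at 3): catalysis is replaced by physical resolution.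
   - Lactol 2 is pivaloylated without a chiral catalyst (pivaloyl chloride, Et3N, DMAP cat., CH2Cl2, −20 °C) to the racemic pivalate F4.
   - Preparative supercritical-fluid chromatography on a polysaccharide chiral phase separates F4 into 3 and the (R)-pivalate F5, which is set aside.

Further compounds
F1 | step 17 | 10,11-bis-O-TBS 4'-O-TIPS derivative of the target | CC[C@@H](C)CC(=O)O[C@@H]1OC=C(CO[Si](C)(C)C(C)(C)C)[C@H]2C[C@H](OC(=O)/C=C\c3ccc(O[Si](C(C)C)(C(C)C)C(C)C)cc3)[C@](O)(CO[Si](C)(C)C(C)(C)C)[C@@H]12
F2 | step 8 | C10 allylic alcohol, 1β-pivalate, C11 methyl ester | CC(C)(C)C(=O)O[C@@H]1OC=C(C(=O)OC)[C@H]2CC=C(CO)[C@@H]12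
F3 | step 8 | 7,8-α-epoxy C10 alcohol, 1β-pivalate, C11 methyl ester | CC(C)(C)C(=O)O[C@@H]1OC=C(C(=O)OC)[C@H]2C[C@H]3O[C@@]3(CO)[C@@H]12
F4 | step 2 | racemic 6-pivaloyloxy-2H-pyran-3(6H)-one | CC(C)(C)C(=O)OC1OCC(=O)C=C1
F5 | step 2 | (R)-6-pivaloyloxy-2H-pyran-3(6H)-one | CC(C)(C)C(=O)O[C@H]1OCC(=O)C=C1
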